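**Strategy.** The ten-membered carbocycle is closed between the vinylic carbon C1 of the (E)-C1=C10 olefin and the unfunctionalised methylene C2 (germacrane numbering, defined below). The feature exploited is the head-to-tail 1,5-diene array C5=C4(C15)–C3–C2–C1=C10(C14) of the cyclodecene ring, in which C4=C5 is the latent epoxide. In one operation 9-BBN hydroborates the terminal vinyl group (C2=C3) of an acyclic (Z)-diene and PdCl2(dppf) couples the B-alkyl borane with an (E)-alkenyl iodide at C1, so both ring olefin geometries are set before closure. The precursor is an iodo-triene whose O8 and C12 are tied in a temporary trans-disubstituted γ-lactone; hydroxyl-directed epoxidation ends the route.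

Key step: step 9

Remark on numbering: ring carbons are C1–C10 (C1=C10 olefin, C4–C5 epoxide, C6 carbinol, C7 branch point, C8 acyloxy carbon); the side chain is C11(–C13 methyl)–C12H2O; C14 is the methyl on C10, C15 the methyl on C4; O6 and O8 are the oxygens on C6 and C8.

Remark on the chemistry (assumption): (S)-methylsuccinic anhydride 1 is taken as purchasable; otherwise it is made in one operation from commercial (S)-methylsuccinic acid with acetyl chloride. CIP descriptors of intermediates change formally with the O-substituents; the SMILES define the configuration.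

**Step 1**
Reactants: 1 (S)-methylsuccinic anhydride; 2 (4S)-4-benzyl-1,3-thiazolidine-2-thione
Product: 4 methyl (2S)-4-[(4S)-4-benzyl-2-sulfanylidene-1,3-thiazolidin-3-yl]-2-methyl-4-oxobutanoate, via imide acid 3 (not isolated)
Conditions: 2, NaH, THF, 0 °C; then 1, 0 °C → rt; then MeI, DMF, rt
Reagents that add atoms: iodomethane CI
Why: N-acylation of the sodium thiazolidinethionate by ring opening of the anhydride at the less hindered carbonyl (flanked by CH2, the future C8), then SN2 O-methylation of the carboxylate; C11 comes unchanged from the chiral pool and any regioisomeric imide should be removable by chromatography.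

**Step 2**
Reactants: 5 (2Z)-3-methylpent-2-en-4-yn-1-ol
Product: 6 (2Z)-3-methylpenta-2,4-dien-1-ol
Conditions: H2 (1 atm, 1 equiv), Pd/CaCO3 poisoned with Pb(OAc)2 (Lindlar catalyst), quinoline, Et2O, 0 °C
Reagents that add atoms: none
Why: Lindlar semihydrogenation should stop the terminal alkyne at the vinyl group and leave the (Z)-trisubstituted olefin untouched, so the C4=C5 geometry is bought with the starting material.

**Step 3**
Reactants: 6 (2Z)-3-methylpenta-2,4-dien-1-ol
Product: 7 (2Z)-3-methylpenta-2,4-dienal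
Conditions: activated MnO2 (15 equiv), CH2Cl2, 0 °C → rt, dark; filtered solution used at once
Reagents that add atoms: none
Why: allylic oxidation with MnO2 is mild enough to keep the (Z)-enal geometry (as for nerol to neral), and the volatile aldehyde is carried on in solution.

**Step 4**
Reactants: 4 imide ester; 7 (2Z)-3-methylpenta-2,4-dienal
Product: 9 methyl (2S,3S)-4-[(4S)-4-benzyl-2-sulfanylidene-1,3-thiazolidin-3-yl]-3-[(1S,2Z)-1-hydroxy-3-methylpenta-2,4-dien-1-yl]-2-methyl-4-oxobutanoate, via trimethylsilyl ether 8 (not isolated)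
Conditions: MgBr2·OEt2 (10 mol%), Et3N, Me3SiCl, EtOAc, rt; then 1 M HCl/THF (1:5), 0 °C
Reagents that add atoms: chlorotrimethylsilane C[Si](C)(C)Cl (its silyl group is carried only by 8 and is removed on the way to 9)
Why: Evans magnesium-halide-catalysed direct anti-aldol reaction, in which soft enolisation occurs only at the imide α-carbon (C7) and the (Z)-magnesium enolate of the (S)-benzylthiazolidinethione should add to the enal in the Evans-anti sense, setting C7 and C6 with the C11 branch anti to O6.

**Step 5**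
Reactants: 9 aldol adduct
Product: 10 methyl (2S,3S)-4-[(4S)-4-benzyl-2-sulfanylidene-1,3-thiazolidin-3-yl]-3-[(1S,2Z)-1-{[tert-butyl(dimethyl)silyl]oxy}-3-methylpenta-2,4-dien-1-yl]-2-methyl-4-oxobutanoate
Conditions: TBSOTf, 2,6-lutidine, CH2Cl2, −78 → 0 °C
Reagents that add atoms: tert-butyldimethylsilyl triflate CC(C)(C)[Si](C)(C)OS(=O)(=O)C(F)(F)F
Why: silylation with the silyl triflate at low temperature should avoid retro-aldol cleavage and blocks O6 until the end.

**Step 6**
Reactants: 10 silyl ether imide
Product: 11 methyl (2S,3S,4S,5Z)-4-{[tert-butyl(dimethyl)silyl]oxy}-3-formyl-2,6-dimethylocta-5,7-dienoate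
Conditions: iBu2AlH (1.2 equiv), CH2Cl2, −78 °C; Rochelle salt work-up
Reagents that add atoms: none
Why: reductive cleavage of the N-acylthiazolidinethione by iBu2AlH should stop at the aldehyde through a stable aluminium hemithioaminal while the methyl ester survives at −78 °C; the auxiliary is recovered.

**Step 7**
Reactants: 11 aldehyde; 12 tributyl(propa-1,2-dien-1-yl)stannane
Product: 14 (3S,4R,5S)-4-[(1S,2Z)-1-{[tert-butyl(dimethyl)silyl]oxy}-3-methylpenta-2,4-dien-1-yl]-3-methyl-5-(prop-2-yn-1-yl)oxolan-2-one, via hydroxy ester 13 (not isolated)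
Conditions: BF3·OEt2, CH2Cl2, −78 °C; aq. NaHCO3; then PPTS (cat.), PhMe, 60 °C
Reagents that add atoms: none
Why: Lewis-acid-mediated SE2′ propargylation through an open transition state, in which Felkin–Anh attack anti to the silyloxy-bearing C6 branch and the 1,3-anti preference of the β-silyloxy aldehyde should reinforce each other and set C8 syn to the C11 branch and anti to O6; mild acid then closes the γ-lactone between O8 and C12.

**Step 8**
Reactants: 14 alkynyl lactone
Product: 15 (3S,4R,5S)-4-[(1S,2Z)-1-{[tert-butyl(dimethyl)silyl]oxy}-3-methylpenta-2,4-dien-1-yl]-5-[(2E)-3-iodo-2-methylprop-2-en-1-yl]-3-methyloxolan-2-one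
Conditions: AlMe3 (3 equiv), Cp2ZrCl2 (20 mol%), H2O (1 equiv), CH2Cl2, −25 °C; then I2, THF, −25 °C, dark
Reagents that add atoms: trimethylaluminium C[Al](C)C; iodine II
Why: Negishi zirconium-catalysed syn-methylalumination of the terminal alkyne places methyl on C10 and aluminium on C1, and iodinolysis with retention gives the (E)-alkenyl iodide; the water-accelerated low-temperature variant should spare the lactone and the diene.

**Step 9**
Reactants: 15 iodo-triene lactone
Product: 17 (3S,3aR,4S,5Z,9E,11aS)-4-{[tert-butyl(dimethyl)silyl]oxy}-3,6,10-trimethyl-3a,4,7,8,11,11a-hexahydrocyclodeca[b]furan-2(3H)-one, via alkylborane 16 (not isolated)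
Conditions: 9-BBN (1.3 equiv), THF, 0 °C → rt; then syringe-pump addition to PdCl2(dppf) (15 mol%), AsPh3, Cs2CO3, H2O (10 equiv), DMF/THF, 45 °C, final 2 mM
Reagents that add atoms: 9-borabicyclo[3.3.1]nonane [H]B1C2CCCC1CCC2 (adds H at C3; its boron stays only in 16)
Why: 9-BBN adds across the C2=C3 vinyl terminus of the (Z)-diene with boron on the unhindered C2 (the trisubstituted C4=C5 and C1=C10 olefins and the lactone are inert), and the hydroxide-activated B-alkyl borane then undergoes intramolecular B-alkyl Suzuki–Miyaura coupling by oxidative addition of the C1–I bond to zerovalent palladium formed from PdCl2(dppf), transmetalation of the primary alkyl group and reductive elimination. The closest known reaction type is the B-alkyl Suzuki macrocyclisation of carbocycles, together with the intermolecular coupling of diene-derived homoallyl boranes with (E)-2-methylalkenyl iodides used to build terpenoid 1,5-dienes. The ten-membered ring closes by reductive elimination from an eleven-membered alkyl(alkenyl)palladacycle, a head-to-tail C(sp3)–C(sp2) closure that is endo with respect to the alkenyl iodide. No stereocentre is created: the (E)-geometry at C1=C10 is transferred stereospecifically from the iodide and the (Z)-geometry at C4=C5 is untouched. The step needs ring closure to beat oligomerisation, β-hydride elimination and protodeboronation; slow addition at high dilution, the large-bite-angle dppf ligand with AsPh3, and the restriction imposed by the trans-disubstituted γ-lactone across C7–C8 and the (Z)-olefin are meant to secure this. Carbonate should not epimerise C11 next to the lactone carbonyl, and any opened hydroxy acid relactonises on acidic work-up.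

**Step 10**
Reactants: 17 macrocyclic lactone
Product: 18 (1S,2R,3S,4Z,8E)-3-{[tert-butyl(dimethyl)silyl]oxy}-2-[(2S)-1-hydroxypropan-2-yl]-5,9-dimethylcyclodeca-4,8-dien-1-ol
Conditions: LiAlH4, THF, 0 °C
Reagents that add atoms: none
Why: hydride reduction of the γ-lactone unmasks O8–H and C12–OH together while the silyl ether keeps O6 blocked; no stereocentre is touched.

**Step 11**
Reactants: 18 diol; 19 angelic acid [(2Z)-2-methylbut-2-enoic acid]
Product: 20 (1S,2R,3S,4Z,8E)-3-{[tert-butyl(dimethyl)silyl]oxy}-5,9-dimethyl-2-[(2S)-1-{[(2Z)-2-methylbut-2-enoyl]oxy}propan-2-yl]cyclodeca-4,8-dien-1-yl (2Z)-2-methylbut-2-enoate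
Conditions: 19 (4 equiv), 2,4,6-trichlorobenzoyl chloride, Et3N, PhMe, rt; then 18, 75 °C
Reagents that add atoms: none
Why: Yamaguchi-type mixed-anhydride esterification without a nucleophilic catalyst should acylate both the primary and the secondary hydroxyl and is the established way to avoid angelate-to-tiglate isomerisation.

**Step 12**
Reactants: 20 silyl ether diangelate
Product: 21 (1S,2S,3S,4Z,8E)-3-hydroxy-5,9-dimethyl-2-[(2S)-1-{[(2Z)-2-methylbut-2-enoyl]oxy}propan-2-yl]cyclodeca-4,8-dien-1-yl (2Z)-2-methylbut-2-enoate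
Conditions: HF·pyridine, excess pyridine, THF, 0 °C → rt
Reagents that add atoms: none
Why: buffered fluoride-mediated desilylation should free O6–H without acyl migration from O8 or acid-induced transannular cyclisation of the diene.

**Step 13**
Reactants: 21 allylic alcohol
Product: 22 CNP0272382.1, (1(10)E,4S,5R,6R,7S,8S,11S)-4,5-epoxy-6-hydroxygermacr-1(10)-ene-8,12-diyl bis[(2Z)-2-methylbut-2-enoate]
Conditions: VO(acac)2 (5 mol%), t-BuOOH (1.5 equiv, decane), CH2Cl2, 0 °C
Reagents that add atoms: tert-butyl hydroperoxide CC(C)(C)OO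
Why: hydroxyl-directed vanadium-catalysed epoxidation, in which the vanadate ester of O6–H should deliver oxygen to the adjacent (Z)-C4=C5 olefin on the face syn to the hydroxyl, as for (Z)-cyclooct-2-enol and (Z)-cyclonon-2-enol, giving the cis-epoxy alcohol and so setting C4 and C5; the isolated C1=C10 olefin and the electron-poor angelates should not react.

**Compound list**
1 | (3S)-3-methyloxolane-2,5-dione, (S)-methylsuccinic anhydride | O=C1[C@@H](C)CC(=O)O1 | starting material
2 | (4S)-4-benzyl-1,3-thiazolidine-2-thione | S=C1N[C@@H](Cc2ccccc2)CS1 | starting material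
3 | (2S)-4-[(4S)-4-benzyl-2-sulfanylidene-1,3-thiazolidin-3-yl]-2-methyl-4-oxobutanoic acid (sodium salt in the flask) | OC(=O)[C@@H](C)CC(=O)N1[C@@H](Cc2ccccc2)CSC1=S | intermediate
4 | methyl (2S)-4-[(4S)-4-benzyl-2-sulfanylidene-1,3-thiazolidin-3-yl]-2-methyl-4-oxobutanoate | COC(=O)[C@@H](C)CC(=O)N1[C@@H](Cc2ccccc2)CSC1=S | intermediate
5 | (2Z)-3-methylpent-2-en-4-yn-1-ol | C#C/C(C)=C\CO | starting material
6 | (2Z)-3-methylpenta-2,4-dien-1-ol | C=C/C(C)=C\CO | intermediate
7 | (2Z)-3-methylpenta-2,4-dienal | C=C/C(C)=C\C=O | intermediate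
8 | trimethylsilyl ether of 9 (O6–SiMe3) | COC(=O)[C@@H](C)[C@@H]([C@@H](O[Si](C)(C)C)/C=C(C)\C=C)C(=O)N1[C@@H](Cc2ccccc2)CSC1=S | intermediate
9 | methyl (2S,3S)-4-[(4S)-4-benzyl-2-sulfanylidene-1,3-thiazolidin-3-yl]-3-[(1S,2Z)-1-hydroxy-3-methylpenta-2,4-dien-1-yl]-2-methyl-4-oxobutanoate | COC(=O)[C@@H](C)[C@@H]([C@@H](O)/C=C(C)\C=C)C(=O)N1[C@@H](Cc2ccccc2)CSC1=S | intermediate
10 | tert-butyldimethylsilyl ether of 9 (O6–TBS) | COC(=O)[C@@H](C)[C@@H]([C@@H](O[Si](C)(C)C(C)(C)C)/C=C(C)\C=C)C(=O)N1[C@@H](Cc2ccccc2)CSC1=S | intermediate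
11 | methyl (2S,3S,4S,5Z)-4-{[tert-butyl(dimethyl)silyl]oxy}-3-formyl-2,6-dimethylocta-5,7-dienoate | COC(=O)[C@@H](C)[C@@H]([C@@H](O[Si](C)(C)C(C)(C)C)/C=C(C)\C=C)C=O | intermediate
12 | tributyl(propa-1,2-dien-1-yl)stannane | C=C=C[Sn](CCCC)(CCCC)CCCC | starting material
13 | methyl (2S,3R,4S,5Z)-4-{[tert-butyl(dimethyl)silyl]oxy}-3-[(1S)-1-hydroxybut-3-yn-1-yl]-2,6-dimethylocta-5,7-dienoate | COC(=O)[C@@H](C)[C@@H]([C@@H](O[Si](C)(C)C(C)(C)C)/C=C(C)\C=C)[C@H](CC#C)O | intermediate
14 | (3S,4R,5S)-4-[(1S,2Z)-1-{[tert-butyl(dimethyl)silyl]oxy}-3-methylpenta-2,4-dien-1-yl]-3-methyl-5-(prop-2-yn-1-yl)oxolan-2-one | O=C1[C@@H](C)[C@@H]([C@@H](O[Si](C)(C)C(C)(C)C)/C=C(C)\C=C)[C@H](CC#C)O1 | intermediate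
15 | (3S,4R,5S)-4-[(1S,2Z)-1-{[tert-butyl(dimethyl)silyl]oxy}-3-methylpenta-2,4-dien-1-yl]-5-[(2E)-3-iodo-2-methylprop-2-en-1-yl]-3-methyloxolan-2-one | O=C1[C@@H](C)[C@@H]([C@@H](O[Si](C)(C)C(C)(C)C)/C=C(C)\C=C)[C@H](C/C(C)=C/I)O1 | intermediate
16 | B-alkyl-9-BBN adduct of 15 (vinyl group turned into CH2–CH2–B on C2; all else as in 15) | O=C1[C@@H](C)[C@@H]([C@@H](O[Si](C)(C)C(C)(C)C)/C=C(C)\CCB2C3CCCC2CCC3)[C@H](C/C(C)=C/I)O1 | intermediate
17 | (3S,3aR,4S,5Z,9E,11aS)-4-{[tert-butyl(dimethyl)silyl]oxy}-3,6,10-trimethyl-3a,4,7,8,11,11a-hexahydrocyclodeca[b]furan-2(3H)-one | O=C2[C@@H](C)[C@H]1[C@@H](O[Si](C)(C)C(C)(C)C)/C=C(C)\CC/C=C(\C)C[C@@H]1O2 | intermediate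
18 | (1S,2R,3S,4Z,8E)-3-{[tert-butyl(dimethyl)silyl]oxy}-2-[(2S)-1-hydroxypropan-2-yl]-5,9-dimethylcyclodeca-4,8-dien-1-ol | OC[C@@H](C)[C@H]1[C@@H](O[Si](C)(C)C(C)(C)C)/C=C(C)\CC/C=C(\C)C[C@@H]1O | intermediate
19 | angelic acid, (2Z)-2-methylbut-2-enoic acid | C/C=C(/C)C(=O)O | starting material
20 | O6-TBS 8,12-diangelate (bis-ester of 18) | C/C=C(/C)C(=O)OC[C@@H](C)[C@H]1[C@@H](O[Si](C)(C)C(C)(C)C)/C=C(C)\CC/C=C(\C)C[C@@H]1OC(=O)/C(C)=C\C | intermediate
21 | (1S,2S,3S,4Z,8E)-3-hydroxy-5,9-dimethyl-2-[(2S)-1-{[(2Z)-2-methylbut-2-enoyl]oxy}propan-2-yl]cyclodeca-4,8-dien-1-yl (2Z)-2-methylbut-2-enoate | C/C=C(/C)C(=O)OC[C@@H](C)[C@H]1[C@@H](O)/C=C(C)\CC/C=C(\C)C[C@@H]1OC(=O)/C(C)=C\C | intermediate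
22 | CNP0272382.1 | C/C=C(/C)C(=O)OC[C@@H](C)[C@H]1[C@@H](O)[C@H]2O[C@@]2(C)CC/C=C(\C)C[C@@H]1OC(=O)/C(C)=C\C | target

**Count.** Total steps: 13. Longest linear sequence: 12 steps (5 → 6 → 7 → 9 → 10 → 11 → 14 → 15 → 17 → 18 → 20 → 21 → 22).

**Steps most likely to fail, with fallbacks**

Step 9. Reductive elimination to the strained ten-membered ring may be slow, so that oligomerisation, β-hydride elimination of the homoallylic alkylpalladium and protodeboronation take over; aqueous base may also open the lactone. The fallback sets out from 15 and comes back at 17. Hydroboration of 15 with 9-BBN as before, followed by oxidation with NaBO3·4H2O, would give the primary alcohol F1. I2/PPh3/imidazole would turn it into the primary iodide F2. Zinc dust with LiCl in THF at rt should insert into the C(sp3)–I bond only, giving the alkylzinc iodide F3. Slow addition of this reagent to Pd(PPh3)4 in THF at high dilution would close the same C1–C2 bond by intramolecular Negishi coupling, without base or water, to return to 17.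

Step 4. The (Z)-enal may isomerise under the amine and magnesium salt, and the ester group and the C11 stereocentre may erode the anti and facial selectivity of the auxiliary (mismatched double stereodifferentiation). The fallback sets out from 1 and 7 and comes back at 11. Opening of 1 with sodium 2-methylpropane-2-thiolate and methylation with MeI would give the thioester F4. Its (E)-enol borinate, made at −78 °C with a menthone-derived chiral dialkylboron bromide (Gennari–Paterson reagent) and Et3N, should add to 7 under reagent control to give the anti-aldol adduct F5. TBSOTf/2,6-lutidine would give the silyl ether F6, and iBu2AlH at −78 °C would reduce the thioester to aldehyde 11.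

Step 13. The ten-membered ring may populate a conformer in which the vanadate-bound O6 reaches the other face of C4=C5, giving poor facial selectivity; acid-induced transannular opening of the new epoxide by C1=C10 is a further risk. The fallback sets out from 21 and comes back at 22. It replaces substrate-directed delivery by reagent control: Ti(OiPr)4, D-(−)-diisopropyl tartrate (the enantiomer for which 21 should be the fast-reacting, erythro-forming secondary allylic alcohol in the Sharpless kinetic-resolution model), t-BuOOH, 4 Å molecular sieves, CH2Cl2, −20 °C. No new compound is made (F0).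

**Further compounds**
F1 | step 9 | (3S,4R,5S)-4-[(1S,2Z)-1-{[tert-butyl(dimethyl)silyl]oxy}-5-hydroxy-3-methylpent-2-en-1-yl]-5-[(2E)-3-iodo-2-methylprop-2-en-1-yl]-3-methyloxolan-2-one | O=C1[C@@H](C)[C@@H]([C@@H](O[Si](C)(C)C(C)(C)C)/C=C(C)\CCO)[C@H](C/C(C)=C/I)O1
F2 | step 9 | primary iodide from F1 (C2–I) | O=C1[C@@H](C)[C@@H]([C@@H](O[Si](C)(C)C(C)(C)C)/C=C(C)\CCI)[C@H](C/C(C)=C/I)O1
F3 | step 9 | alkylzinc iodide from F2 (C2–ZnI) | O=C1[C@@H](C)[C@@H]([C@@H](O[Si](C)(C)C(C)(C)C)/C=C(C)\CC[Zn]I)[C@H](C/C(C)=C/I)O1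
F4 | step 4 | methyl (2S)-4-(tert-butylsulfanyl)-2-methyl-4-oxobutanoate | COC(=O)[C@@H](C)CC(=O)SC(C)(C)C
F5 | step 4 | methyl (2S,3S)-4-(tert-butylsulfanyl)-3-[(1S,2Z)-1-hydroxy-3-methylpenta-2,4-dien-1-yl]-2-methyl-4-oxobutanoate | COC(=O)[C@@H](C)[C@@H]([C@@H](O)/C=C(C)\C=C)C(=O)SC(C)(C)C
F6 | step 4 | tert-butyldimethylsilyl ether of F5 | COC(=O)[C@@H](C)[C@@H]([C@@H](O[Si](C)(C)C(C)(C)C)/C=C(C)\C=C)C(=O)SC(C)(C)C
F0 | step 13 | none | none
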